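**Retrosynthetic overview**

- The target comes from its tri-O-benzyl ether, which comes from a cyclic hemiketal: the C2–aryl bond is made by adding the protected 3,4-dihydroxy-5-methoxyphenyl-lithium to a δ-lactone, and C2–H by silane reduction.
- The δ-lactone comes from a C2-symmetric bis-lactone, 2,6-dioxabicyclo[3.3.1]nonane-3,7-dione. One lactone is kept as the future oxane; the other is opened by 4-(benzyloxy)phenyl-lithium and its C=O is reduced to CH2 to give the arylethyl chain.
- The bis-lactone comes from (4S,6S)-nona-1,8-diene-4,6-diol in one ozonolysis/oxidation operation. The diol comes from propane-1,3-diol and allyl acetate by a two-directional Ir allylation that sets both carbinol centres.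
- Ring order: both oxane (lactone) rings close together in step 2; one survives to the target, the other is cleaved in step 3. Both benzene rings are bought.

Assumption: (S)-Cl,MeO-BIPHEP is taken to be the ligand antipode that gives the (4S,6S)-diene diol in step 1; if the sense of induction is the reverse, the (R)-ligand is used and nothing else changes.

**Route**

Step 1
Reactants: 1 propane-1,3-diol; 2 allyl acetate
Product: 4 (4S,6S)-nona-1,8-diene-4,6-diol, via mono-allylated diol 3 (not isolated)
Conditions: [Ir(cod)Cl]2 (5 mol%), (S)-Cl,MeO-BIPHEP (10 mol%), 4-Cl-3-NO2-C6H3CO2H (20 mol%), Cs2CO3 (40 mol%), 2 (10 equiv), dioxane, 90 °C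
Reagents that add atoms: none
Why: Krische iridium-catalysed transfer-hydrogenative carbonyl allylation run in both directions; each CH2OH terminus is dehydrogenated in situ and allylated by the chiral allyl-iridium catalyst, so both carbinol centres are set by the catalyst, the second addition amplifies the ee, and the minor meso diol is removed by chromatography.

Step 2
Reactants: 4 (4S,6S)-nona-1,8-diene-4,6-diol
Product: 7 (1R,5R)-2,6-dioxabicyclo[3.3.1]nonane-3,7-dione, via dialdehyde 5 (not isolated), via bis-lactol 6 (not isolated)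
Conditions: O3, CH2Cl2, −78 °C; PPh3 (2.0 equiv), −78 °C → rt; then TEMPO (20 mol%), PhI(OAc)2 (2.4 equiv), rt
Reagents that add atoms: ozone, [O-][O+]=O
Why: Ozonolysis with reductive work-up turns both vinyl groups into aldehydes, each is captured at once by the 1,5-related hydroxyl so that both oxane rings close in the same operation (the anti diol is the diastereomer that fits the bicyclo[3.3.1] frame), and TEMPO/PhI(OAc)2 oxidises the two lactols to lactones without touching the carbinol centres (ozonolysis, double hemiacetalisation, lactol oxidation).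

Step 3
Reactants: 7 (1R,5R)-2,6-dioxabicyclo[3.3.1]nonane-3,7-dione; 8 1-(benzyloxy)-4-bromobenzene
Product: 10 (4R,6R)-6-{2-[4-(benzyloxy)phenyl]-2-oxoethyl}-4-hydroxyoxan-2-one, via aryllithium 9 (not isolated)
Conditions: 8, n-BuLi, THF, −78 °C; add to 7 (1.3 equiv), THF, −78 °C; AcOH quench at −78 °C
Reagents that add atoms: none
Why: Organolithium addition to a lactone: at −78 °C one aryl group is transferred to one of the two equivalent carbonyls of C2-symmetric 7 and the reaction stops there until the acid quench, which releases the aryl ketone and the hydroxyl that becomes the C4–OH of the target; no stereocentre is touched.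

Step 4
Reactants: 10 (4R,6R)-6-{2-[4-(benzyloxy)phenyl]-2-oxoethyl}-4-hydroxyoxan-2-one
Product: 12 (4R,6S)-6-{2-[4-(benzyloxy)phenyl]ethyl}-4-hydroxyoxan-2-one, via benzylic carbinol 11 (not isolated)
Conditions: Et3SiH (4 equiv), TFA, CH2Cl2, 0 °C → rt; aq. NaHCO3
Reagents that add atoms: none
Why: Kursanov–Parnes ionic hydrogenation: acid ionises the p-alkoxy-stabilised benzylic position and Et3SiH delivers hydride twice (ketone to carbinol to CH2), while the lactone, the aliphatic hydroxyl and the benzyl ether are left alone; no stereocentre is involved (the C6 descriptor changes only through CIP priorities).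

Step 5
Reactants: 13 5-bromo-2-hydroxy-3-methoxybenzaldehyde
Product: 15 5-bromo-3-methoxybenzene-1,2-diol, via aryl formate 14 (not isolated)
Conditions: 30% H2O2, 1 M NaOH, 0 °C → rt; then HCl
Reagents that add atoms: hydrogen peroxide, OO
Why: Dakin oxidation: hydroperoxide adds to the ortho-hydroxy aldehyde, aryl migration to oxygen gives the aryl formate, and hydrolysis frees the second phenol, so CHO becomes OH with bromine para to the central oxygen.

Step 6
Reactants: 15 5-bromo-3-methoxybenzene-1,2-diol
Product: 16 1,2-bis(benzyloxy)-5-bromo-3-methoxybenzene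
Conditions: BnBr (2.3 equiv), K2CO3, DMF, 60 °C
Reagents that add atoms: benzyl bromide, BrCc1ccccc1
Why: Double Williamson ether synthesis (SN2 of the catecholate on benzyl bromide) protects both phenols as groups that leave in the final hydrogenolysis.

Step 7
Reactants: 12 (4R,6S)-6-{2-[4-(benzyloxy)phenyl]ethyl}-4-hydroxyoxan-2-one; 16 1,2-bis(benzyloxy)-5-bromo-3-methoxybenzene
Product: 19 (4R,6S)-2-[3,4-bis(benzyloxy)-5-methoxyphenyl]-6-{2-[4-(benzyloxy)phenyl]ethyl}oxane-2,4-diol, via silyl ether 17 (not isolated), via aryllithium 18 (not isolated)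
Conditions: 12, TMSCl, Et3N, CH2Cl2, 0 °C, filter, evaporate; 16, n-BuLi, THF, −78 °C; combine in THF, −78 °C; 1 M HCl, THF, 0 °C
Reagents that add atoms: none
Why: C-aryl glycoside tactic: after transient O-silylation, the aryllithium from Br–Li exchange adds once to the δ-lactone carbonyl at −78 °C to give the cyclic hemiketal and the C2–aryl bond; C4 and C6 are untouched and the anomeric configuration is irrelevant.

Step 8
Reactants: 19 (4R,6S)-2-[3,4-bis(benzyloxy)-5-methoxyphenyl]-6-{2-[4-(benzyloxy)phenyl]ethyl}oxane-2,4-diol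
Product: 20 (2S,4R,6S)-2-[3,4-bis(benzyloxy)-5-methoxyphenyl]-6-{2-[4-(benzyloxy)phenyl]ethyl}oxan-4-ol
Conditions: Et3SiH (3 equiv), TFA (5 equiv), CH2Cl2, −30 → 0 °C
Reagents that add atoms: none
Why: Kishi-type reductive etherification: acid ionises the anomeric hydroxyl and Et3SiH delivers hydride axially to the half-chair that carries the C6 chain pseudo-equatorial, so the aryl group ends equatorial and cis to both the C6 chain and the C4 hydroxyl (2S), which is also the most stable, all-equatorial isomer.

Step 9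
Reactants: 20 (2S,4R,6S)-2-[3,4-bis(benzyloxy)-5-methoxyphenyl]-6-{2-[4-(benzyloxy)phenyl]ethyl}oxan-4-ol
Product: 21 (2S,4R,6S)-2-(3,4-dihydroxy-5-methoxyphenyl)-6-[2-(4-hydroxyphenyl)ethyl]oxan-4-ol
Conditions: H2 (1 atm), 10% Pd/C, EtOAc/MeOH, rt
Reagents that add atoms: none
Why: Pd-catalysed hydrogenolysis of the three benzyl ethers under neutral, 1 atm conditions that 2-aryl-oxane benzylic ethers and the three stereocentres normally tolerate.

**Compound list**

1 | propane-1,3-diol | OCCCO | starting material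
2 | allyl acetate (prop-2-enyl acetate) | CC(=O)OCC=C | starting material
3 | (3S)-hex-5-ene-1,3-diol | C=CC[C@H](O)CCO | intermediate (not isolated)
4 | (4S,6S)-nona-1,8-diene-4,6-diol (C2-symmetric anti diol) | C=CC[C@H](O)C[C@@H](O)CC=C | intermediate
5 | (3R,5R)-3,5-dihydroxyheptanedial | O=CC[C@H](O)C[C@@H](O)CC=O | intermediate (not isolated)
6 | (1R,5R)-2,6-dioxabicyclo[3.3.1]nonane-3,7-diol (bis-lactol, anomer mixture) | OC1C[C@H]2C[C@H](CC(O)O2)O1 | intermediate (not isolated)
7 | (1R,5R)-2,6-dioxabicyclo[3.3.1]nonane-3,7-dione (C2-symmetric bis-lactone; descriptors differ from 4 only through CIP priorities) | O=C1C[C@H]2C[C@H](CC(=O)O2)O1 | intermediate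
8 | 1-(benzyloxy)-4-bromobenzene | Brc1ccc(OCc2ccccc2)cc1 | starting material
9 | [4-(benzyloxy)phenyl]lithium | [Li]c1ccc(OCc2ccccc2)cc1 | intermediate (not isolated)
10 | (4R,6R)-6-{2-[4-(benzyloxy)phenyl]-2-oxoethyl}-4-hydroxyoxan-2-one (4-OH and C6 chain cis) | O=C1C[C@H](O)C[C@H](CC(=O)c2ccc(OCc3ccccc3)cc2)O1 | intermediate
11 | (4R,6R)-6-{2-[4-(benzyloxy)phenyl]-2-hydroxyethyl}-4-hydroxyoxan-2-one (both carbinol epimers) | O=C1C[C@H](O)C[C@H](CC(O)c2ccc(OCc3ccccc3)cc2)O1 | intermediate (not isolated)
12 | (4R,6S)-6-{2-[4-(benzyloxy)phenyl]ethyl}-4-hydroxyoxan-2-one (cis) | O=C1C[C@H](O)C[C@H](CCc2ccc(OCc3ccccc3)cc2)O1 | intermediate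
13 | 5-bromo-2-hydroxy-3-methoxybenzaldehyde | COc1cc(Br)cc(C=O)c1O | starting material
14 | 5-bromo-2-hydroxy-3-methoxyphenyl formate | COc1cc(Br)cc(OC=O)c1O | intermediate (not isolated)
15 | 5-bromo-3-methoxybenzene-1,2-diol | COc1cc(Br)cc(O)c1O | intermediate
16 | 1,2-bis(benzyloxy)-5-bromo-3-methoxybenzene | COc1cc(Br)cc(OCc2ccccc2)c1OCc1ccccc1 | intermediate
17 | (4R,6S)-6-{2-[4-(benzyloxy)phenyl]ethyl}-4-[(trimethylsilyl)oxy]oxan-2-one | O=C1C[C@H](O[Si](C)(C)C)C[C@H](CCc2ccc(OCc3ccccc3)cc2)O1 | intermediate (not isolated)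
18 | [3,4-bis(benzyloxy)-5-methoxyphenyl]lithium | COc1cc([Li])cc(OCc2ccccc2)c1OCc1ccccc1 | intermediate (not isolated)
19 | (4R,6S)-2-[3,4-bis(benzyloxy)-5-methoxyphenyl]-6-{2-[4-(benzyloxy)phenyl]ethyl}oxane-2,4-diol (hemiketal, both C2 anomers) | COc1cc(C2(O)C[C@H](O)C[C@H](CCc3ccc(OCc4ccccc4)cc3)O2)cc(OCc2ccccc2)c1OCc1ccccc1 | intermediate
20 | (2S,4R,6S)-2-[3,4-bis(benzyloxy)-5-methoxyphenyl]-6-{2-[4-(benzyloxy)phenyl]ethyl}oxan-4-ol (all-cis) | COc1cc([C@@H]2C[C@H](O)C[C@H](CCc3ccc(OCc4ccccc4)cc3)O2)cc(OCc2ccccc2)c1OCc1ccccc1 | intermediate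
21 | (2S,4R,6S)-2-(3,4-dihydroxy-5-methoxyphenyl)-6-[2-(4-hydroxyphenyl)ethyl]oxan-4-ol (all-cis) | COc1cc([C@@H]2C[C@H](O)C[C@H](CCc3ccc(O)cc3)O2)cc(O)c1O | target

**Count and risks**

Total step count: 9. Longest linear sequence: 7 (steps 1, 2, 3, 4, 7, 8, 9); steps 5 and 6 make the aryl bromide for step 7.

The three steps most likely to fail:

Step 3 (single aryl transfer to the bis-lactone). The β-acyloxy lactone can enolise and eliminate under the basic aryllithium, and a second addition can compete. The fallback sets out from bis-lactol 6 and comes back at carbinol 11. Step 2 is stopped after the PPh3 stage and 6 is isolated. It is treated with aryllithium 9 (about 3 equiv, the first two consumed by the lactol hydroxyls; THF, −78 → 0 °C), which adds to one masked aldehyde to give (4R,6R)-6-{2-[4-(benzyloxy)phenyl]-2-hydroxyethyl}oxane-2,4-diol F1. TEMPO/PhI(OAc)2 then oxidises the remaining lactol to the lactone, giving 11 (any over-oxidised material is ketone 10). Both are taken to 12 by the step 4 conditions.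

Step 4 (ketone to CH2 with Et3SiH/TFA). The β-hydroxy lactone may dehydrate, or the reduction may stall at a benzylic ether. The fallback sets out from 10 and comes back at 12. Ketone 10 is condensed with tosylhydrazide (EtOH, rt) to the tosylhydrazone N'-{1-[4-(benzyloxy)phenyl]-2-[(2S,4R)-4-hydroxy-6-oxooxan-2-yl]ethylidene}-4-methylbenzenesulfonohydrazide F2. This is reduced with catecholborane (CHCl3, 0 °C) and decomposed with NaOAc·3H2O at reflux, losing sulfinate and nitrogen to give 12 under non-acidic conditions.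

Step 7 (aryllithium addition to the silylated hydroxy-lactone). Enolisation of the lactone or incomplete addition would waste the two-step aryl bromide. The fallback sets out from 12 and comes back at 20, bypassing step 8 as well. Lactone 12 is reduced with DIBAL-H (CH2Cl2, −78 °C) to the lactol (4R,6S)-6-{2-[4-(benzyloxy)phenyl]ethyl}oxane-2,4-diol F3. Aryllithium 18 (about 3 equiv, THF, −78 → 0 °C) adds to its open aldehyde form to give (3R,5S)-1-[3,4-bis(benzyloxy)-5-methoxyphenyl]-7-[4-(benzyloxy)phenyl]heptane-1,3,5-triol F4 as a C1 mixture. Catalytic TsOH in CH2Cl2 ionises the electron-rich benzylic carbinol, and the C5 hydroxyl closes the oxane under thermodynamic control to the all-equatorial 20.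

**Further compounds**

F1 | step 3 | (4R,6R)-6-{2-[4-(benzyloxy)phenyl]-2-hydroxyethyl}oxane-2,4-diol | OC1C[C@H](O)C[C@H](CC(O)c2ccc(OCc3ccccc3)cc2)O1
F2 | step 4 | N'-{1-[4-(benzyloxy)phenyl]-2-[(2S,4R)-4-hydroxy-6-oxooxan-2-yl]ethylidene}-4-methylbenzenesulfonohydrazide | O=C1C[C@H](O)C[C@H](CC(=NNS(=O)(=O)c2ccc(C)cc2)c2ccc(OCc3ccccc3)cc2)O1
F3 | step 7 | (4R,6S)-6-{2-[4-(benzyloxy)phenyl]ethyl}oxane-2,4-diol | OC1C[C@H](O)C[C@H](CCc2ccc(OCc3ccccc3)cc2)O1
F4 | step 7 | (3R,5S)-1-[3,4-bis(benzyloxy)-5-methoxyphenyl]-7-[4-(benzyloxy)phenyl]heptane-1,3,5-triol | COc1cc(C(O)C[C@H](O)C[C@@H](O)CCc2ccc(OCc3ccccc3)cc2)cc(OCc2ccccc2)c1OCc1ccccc1
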